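The plan opens the pyrrole ring of indole B at C3–C3a and N1–C7a. The feature exploited is that its benzo ring (C3a to C7a, oxygen on C5, para to C7a) maps atom for atom onto 1,4-benzoquinone, while N1–C2–C3 is an enamine of the arylacetaldehyde attached to C4 of the central ring. One Nenitzescu annulation forms both bonds, closes the five-membered ring and leaves C5–OH as the only unmasked oxygen. The congested C3–aryl junction needs no coupling because the aryl group arrives on the enamine. The precursor is the (E) secondary enamine of [4-(6-methoxy-1-tosylindol-3-yl)-2,3,5,6-tetramethoxyphenyl]acetaldehyde and 2-(phenylsulfonyl)ethylamine.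

Key step: step 8

Remarks on the chemistry (design choices and one assumption)
- Assumption: the condensation product of step 7 is a mobile aldimine/enamine mixture. Both tautomers are numbered, the enamine is the reactive one, and the material is used without purification.
- Indole A carries tosyl rather than an alkyl group. A 1-alkyl-6-methoxy-3-arylindole is a good C2 nucleophile, because the 6-methoxy group stabilises the C3 cation, and it would compete with the enamine for the activated quinone.
- The enamine nitrogen carries 2-(phenylsulfonyl)ethyl, which is removed by base-induced β-elimination. Dissolving-metal debenzylation is avoided because the four flanked, out-of-plane methoxy groups of the central ring are prone to reductive C–O cleavage.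
- CH2Cl2 replaces nitromethane in the annulation, because nitromethane could add to the aldimine tautomer (aza-Henry reaction).

Step 1
Reactants: 1 1,2,4,5-tetramethoxybenzene; 2 oxirane (ethylene oxide)
Product: 4 2-(2,3,5,6-tetramethoxyphenyl)ethanol, via aryllithium 3 (not isolated)
Conditions: n-BuLi (1.1 equiv), TMEDA, THF, 0 °C → rt; then 2 (THF solution), −78 °C → rt; H2O quench
Reagents that add atoms: none
Why: Directed ortho-metalation takes place at a ring C–H flanked by two methoxy groups, and the aryllithium opens oxirane by SN2 attack, installing the two carbons that become C3 and C2 of indole B.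

Step 2
Reactants: 4 2-(2,3,5,6-tetramethoxyphenyl)ethanol
Product: 5 2-(4-bromo-2,3,5,6-tetramethoxyphenyl)ethanol
Conditions: NBS (1.05 equiv), dry MeCN, 0 °C → rt, dark
Reagents that add atoms: N-bromosuccinimide, O=C1CCC(=O)N1Br
Why: Electrophilic aromatic bromination can only strike the single remaining C–H of the electron-rich ring, and anhydrous NBS avoids oxidative demethylation and spares the primary alcohol.

Step 3
Reactants: 6 6-methoxyindole
Product: 8 3-iodo-6-methoxy-1-tosylindole, via 3-iodo-6-methoxyindole 7 (not isolated)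
Conditions: I2 (1.0 equiv), KOH (powder, excess), DMF, rt; then TsCl (1.3 equiv), 0 °C → rt
Reagents that add atoms: iodine, II; p-toluenesulfonyl chloride, Cc1ccc(S(=O)(=O)Cl)cc1
Why: Electrophilic iodination of the free indole is C3-selective and the labile iodide is N-sulfonylated in the same basic solution, so halogenation precedes the deactivating tosyl group and cannot stray onto the methoxy-activated benzo ring.

Step 4
Reactants: 8 3-iodo-6-methoxy-1-tosylindole
Product: 9 6-methoxy-3-(4,4,5,5-tetramethyl-1,3,2-dioxaborolan-2-yl)-1-tosylindole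
Conditions: B2pin2, PdCl2(dppf) (3 mol %), KOAc, 1,4-dioxane, 85 °C
Reagents that add atoms: bis(pinacolato)diboron, CC1(C)OB(OC1(C)C)B1OC(C)(C)C(C)(C)O1
Why: In this Miyaura borylation the C3–I bond of an N-sulfonylindole adds readily to zerovalent palladium, and KOAc is too weak a base to cleave the sulfonamide or promote homocoupling.

Step 5
Reactants: 5 2-(4-bromo-2,3,5,6-tetramethoxyphenyl)ethanol; 9 6-methoxy-3-(pinacolboryl)-1-tosylindole
Product: 10 2-[4-(6-methoxy-1-tosylindol-3-yl)-2,3,5,6-tetramethoxyphenyl]ethanol
Conditions: Pd(OAc)2 (5 mol %), SPhos (10 mol %), K3PO4, toluene–H2O, 95 °C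
Reagents that add atoms: none
Why: In this Suzuki–Miyaura coupling the bulky, electron-rich biarylphosphine is suited to di-ortho-substituted electron-rich aryl bromides, the N-tosyl boronate resists protodeboronation, and the free primary alcohol is tolerated.

Step 6
Reactants: 10 2-[4-(6-methoxy-1-tosylindol-3-yl)-2,3,5,6-tetramethoxyphenyl]ethanol
Product: 11 [4-(6-methoxy-1-tosylindol-3-yl)-2,3,5,6-tetramethoxyphenyl]acetaldehyde
Conditions: Dess–Martin periodinane (1.2 equiv), CH2Cl2, 0 °C → rt
Reagents that add atoms: none
Why: Dess–Martin oxidation stops at the aldehyde under non-aqueous conditions and leaves the tosyl-deactivated indole and the methoxyarene untouched.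

Step 7
Reactants: 11 [4-(6-methoxy-1-tosylindol-3-yl)-2,3,5,6-tetramethoxyphenyl]acetaldehyde; 12 2-(phenylsulfonyl)ethanamine hydrochloride
Product: 14 (E)-2-[4-(6-methoxy-1-tosylindol-3-yl)-2,3,5,6-tetramethoxyphenyl]-N-[2-(phenylsulfonyl)ethyl]ethenamine, via aldimine 13 (not isolated)
Conditions: Et3N (1.0 equiv), MgSO4, CH2Cl2, rt; switch to toluene, filter, concentrate, use at once
Reagents that add atoms: none
Why: Dehydrative condensation of an aldehyde with a primary amine gives the aldimine, which equilibrates with the secondary enamine (imine–enamine tautomerism), the (E) geometry keeping nitrogen away from the bulky aryl group.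

Step 8
Reactants: 14 (E)-enamine; 15 1,4-benzoquinone
Product: 18 3-[4-(6-methoxy-1-tosylindol-3-yl)-2,3,5,6-tetramethoxyphenyl]-1-[2-(phenylsulfonyl)ethyl]indol-5-ol, via hydroquinone adduct 16 (not isolated), via quinone adduct 17 (not isolated)
Conditions: 15 (1.2 equiv), ZnCl2 (0.3 equiv, Et2O solution), 4 Å molecular sieves, CH2Cl2, 0 °C → rt, Ar; slow addition of 14 to 15
Reagents that add atoms: none
Why: Proposed new method: the aryl-bearing β-carbon of 14 should add in conjugate fashion to ZnCl2-activated 15 to give, after proton shifts, hydroquinone 16, which a further molecule of 15 oxidises to quinone 17; the N–H, lying cis to the quinone ring, then adds to the neighbouring C=O, water leaves, and the quinone-iminium ion is reduced by the hydroquinone generated before, so the net equation is 14 + 15 → 18 + H2O. The closest known reaction type is the Nenitzescu synthesis of 5-hydroxyindoles from 1,4-benzoquinone and β-aminocrotonic esters, also in its ZnCl2-catalysed form; what is new is an aldehyde-derived enamine that has an aryl group in place of the stabilising ester. The one new ring, the pyrrole ring of indole B, is closed by 5-exo-trig attack of nitrogen on the quinone carbonyl followed by dehydration (N1–C7a), after the intermolecular C3–C3a bond has been made; no stereocentre arises. C- rather than N-attack is favoured by the soft enamine carbon, by Lewis-acid activation of the quinone and by the inductively weakened sulfonylethyl nitrogen; closure through nitrogen rather than oxygen is favoured because the aminal-type O-adduct of a secondary enamine can reopen whereas N-closure ends in an aromatic indole, and Brønsted acid, which would expel the amine toward a benzofuran, is excluded. The tosyl group removes the nucleophilicity of C2 of indole A, so the enamine is the only partner for the quinone, and the symmetry of 15 leaves C5 as the only possible site for the hydroxyl group. Molecular sieves take up the water formed and slow addition of 14 keeps the quinone in excess, which limits hydrolysis and double addition.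

Step 9
Reactants: 18 3-[4-(6-methoxy-1-tosylindol-3-yl)-2,3,5,6-tetramethoxyphenyl]-1-[2-(phenylsulfonyl)ethyl]indol-5-ol
Product: 20 3-[4-(6-methoxy-1H-indol-3-yl)-2,3,5,6-tetramethoxyphenyl]-1H-indol-5-ol (target), via N-tosyl hydroxyindole 19 (not isolated)
Conditions: KOtBu (6 equiv), THF, 0 °C → rt, Ar; then KOH (large excess), MeOH–H2O, 65 °C, Ar; aq HCl to pH 6
Reagents that add atoms: none
Why: E1cB retro-Michael loss of the 2-(phenylsulfonyl)ethyl group, a known base-labile N-protecting group of pyrroles and indoles, is followed by alkaline hydrolysis of the N-sulfonylindole; the aryl methyl ethers are inert to base, methanol traps the released vinyl sulfone, and exclusion of air protects the phenoxide.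

Compound list
1 | 1,2,4,5-tetramethoxybenzene | COc1cc(OC)c(OC)cc1OC | starting material
2 | oxirane (ethylene oxide) | C1CO1 | starting material
3 | (2,3,5,6-tetramethoxyphenyl)lithium, formed in situ | [Li]c1c(OC)c(OC)cc(OC)c1OC | intermediate
4 | 2-(2,3,5,6-tetramethoxyphenyl)ethanol | OCCc1c(OC)c(OC)cc(OC)c1OC | intermediate
5 | 2-(4-bromo-2,3,5,6-tetramethoxyphenyl)ethanol | OCCc1c(OC)c(OC)c(Br)c(OC)c1OC | intermediate
6 | 6-methoxyindole | COc1ccc2cc[nH]c2c1 | starting material
7 | 3-iodo-6-methoxyindole, formed in situ | COc1ccc2c(I)c[nH]c2c1 | intermediate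
8 | 3-iodo-6-methoxy-1-tosylindole | COc1ccc2c(I)cn(S(=O)(=O)c3ccc(C)cc3)c2c1 | intermediate
9 | 6-methoxy-3-(4,4,5,5-tetramethyl-1,3,2-dioxaborolan-2-yl)-1-tosylindole | COc1ccc2c(B3OC(C)(C)C(C)(C)O3)cn(S(=O)(=O)c3ccc(C)cc3)c2c1 | intermediate
10 | 2-[4-(6-methoxy-1-tosylindol-3-yl)-2,3,5,6-tetramethoxyphenyl]ethanol | COc1ccc2c(-c3c(OC)c(OC)c(CCO)c(OC)c3OC)cn(S(=O)(=O)c3ccc(C)cc3)c2c1 | intermediate
11 | [4-(6-methoxy-1-tosylindol-3-yl)-2,3,5,6-tetramethoxyphenyl]acetaldehyde | COc1ccc2c(-c3c(OC)c(OC)c(CC=O)c(OC)c3OC)cn(S(=O)(=O)c3ccc(C)cc3)c2c1 | intermediate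
12 | 2-(phenylsulfonyl)ethanamine hydrochloride | Cl.NCCS(=O)(=O)c1ccccc1 | starting material
13 | (E)-aldimine of 11 with 2-(phenylsulfonyl)ethanamine, formed in situ | COc1ccc2c(-c3c(OC)c(OC)c(C/C=N/CCS(=O)(=O)c4ccccc4)c(OC)c3OC)cn(S(=O)(=O)c3ccc(C)cc3)c2c1 | intermediate
14 | (E)-2-[4-(6-methoxy-1-tosylindol-3-yl)-2,3,5,6-tetramethoxyphenyl]-N-[2-(phenylsulfonyl)ethyl]ethenamine | COc1ccc2c(-c3c(OC)c(OC)c(/C=C/NCCS(=O)(=O)c4ccccc4)c(OC)c3OC)cn(S(=O)(=O)c3ccc(C)cc3)c2c1 | intermediate
15 | 1,4-benzoquinone | O=C1C=CC(=O)C=C1 | starting material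
16 | 2-{1-aryl-2-[2-(phenylsulfonyl)ethylamino]ethenyl}benzene-1,4-diol (aryl = the central ring bearing indole A; N cis to the diol ring), formed in situ | COc1ccc2c(-c3c(OC)c(OC)c(/C(=C/NCCS(=O)(=O)c4ccccc4)c4cc(O)ccc4O)c(OC)c3OC)cn(S(=O)(=O)c3ccc(C)cc3)c2c1 | intermediate
17 | 2-{1-aryl-2-[2-(phenylsulfonyl)ethylamino]ethenyl}-1,4-benzoquinone (N cis to the quinone ring), formed in situ | COc1ccc2c(-c3c(OC)c(OC)c(/C(=C/NCCS(=O)(=O)c4ccccc4)C4=CC(=O)C=CC4=O)c(OC)c3OC)cn(S(=O)(=O)c3ccc(C)cc3)c2c1 | intermediate
18 | 3-[4-(6-methoxy-1-tosylindol-3-yl)-2,3,5,6-tetramethoxyphenyl]-1-[2-(phenylsulfonyl)ethyl]indol-5-ol | COc1ccc2c(-c3c(OC)c(OC)c(-c4cn(CCS(=O)(=O)c5ccccc5)c5ccc(O)cc45)c(OC)c3OC)cn(S(=O)(=O)c3ccc(C)cc3)c2c1 | intermediate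
19 | 3-[4-(6-methoxy-1-tosylindol-3-yl)-2,3,5,6-tetramethoxyphenyl]-1H-indol-5-ol, formed in situ | COc1ccc2c(-c3c(OC)c(OC)c(-c4c[nH]c5ccc(O)cc45)c(OC)c3OC)cn(S(=O)(=O)c3ccc(C)cc3)c2c1 | intermediate
20 | 3-[4-(6-methoxy-1H-indol-3-yl)-2,3,5,6-tetramethoxyphenyl]-1H-indol-5-ol (CNP0234672.0) | COc1ccc2c(-c3c(OC)c(OC)c(-c4c[nH]c5ccc(O)cc45)c(OC)c3OC)c[nH]c2c1 | target

Total step count: 9. Longest linear sequence: 7 (steps 1, 2, 5–9 or steps 3, 4, 5–9).

Steps most likely to fail

Step 8.
- What may go wrong: the unstabilised enamine may close through oxygen and lose the amine toward a benzofuran. It may also attack the quinone through nitrogen, be degraded oxidatively, or be hydrolysed by the water released.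
- Fallback (known chemistry, from 11 back to 19): condensation of 11 with commercial 4-(benzyloxy)phenylhydrazine hydrochloride (Cl.NNc1ccc(OCc2ccccc2)cc1) in EtOH at rt should give the 4-(benzyloxy)phenylhydrazone F1.
- Warming in AcOH at 80 °C should then trigger Fischer indolisation. The [3,3]-shift of the ene-hydrazine makes the aryl-bearing carbon C3, and the para-substituted hydrazine allows only the 5-oxygenated isomer, giving the 5-benzyloxyindole F2.
- Hydrogenolysis (H2, Pd/C, EtOAc–EtOH) frees the phenol and gives 19, which is carried to 20 by the KOH stage of step 9.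

Step 5.
- What may go wrong: oxidative addition and transmetalation at the doubly ortho-flanked C–Br bond may be so slow that protodeboronation of the indolylboronate and hydrodebromination take over.
- Fallback (roles of the partners reversed, from 4 and 8 back to 10): n-BuLi (2.2 equiv, TMEDA, THF, 0 °C → rt) should remove the O–H proton and the last ring C–H of 4, which again lies between two methoxy groups, to give the dilithio species F3.
- ZnCl2 converts this into the arylzinc chloride F4.
- Negishi coupling with the reactive, unhindered iodide 8 (Pd2(dba)3, SPhos, THF, 60 °C) and aqueous work-up should deliver 10.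
- Steps 2 and 4 then become unnecessary.

Step 9.
- What may go wrong: β-elimination may stay incomplete, the released Michael acceptor may re-add to phenoxide or indolide, and the electron-rich hydroxyindole may be oxidised by traces of air in strong base.
- Fallback (reductive instead of eliminative unmasking, from 11 back to 20): benzylamine (NCc1ccccc1) replaces 12 in the condensation and gives the N-benzyl enamine F5.
- Annulation with 15 under the conditions of step 8 gives the 1-benzylindol-5-ol F6.
- Sodium in NH3–THF at −78 °C, added only until the blue colour just persists and then quenched with NH4Cl, cleaves the N–benzyl and N–tosyl bonds together. The short contact time is meant to spare the methoxy groups.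

Further compounds
F1 | step 8 | (E)-4-(benzyloxy)phenylhydrazone of aldehyde 11 | COc1ccc2c(-c3c(OC)c(OC)c(C/C=N/Nc4ccc(OCc5ccccc5)cc4)c(OC)c3OC)cn(S(=O)(=O)c3ccc(C)cc3)c2c1
F2 | step 8 | 5-(benzyloxy)-3-[4-(6-methoxy-1-tosylindol-3-yl)-2,3,5,6-tetramethoxyphenyl]-1H-indole | COc1ccc2c(-c3c(OC)c(OC)c(-c4c[nH]c5ccc(OCc6ccccc6)cc45)c(OC)c3OC)cn(S(=O)(=O)c3ccc(C)cc3)c2c1
F3 | step 5 | lithium 2-(4-lithio-2,3,5,6-tetramethoxyphenyl)ethoxide | [Li]OCCc1c(OC)c(OC)c([Li])c(OC)c1OC
F4 | step 5 | lithium 2-[4-(chlorozincio)-2,3,5,6-tetramethoxyphenyl]ethoxide | [Li]OCCc1c(OC)c(OC)c([Zn]Cl)c(OC)c1OC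
F5 | step 9 | (E)-N-benzyl-2-[4-(6-methoxy-1-tosylindol-3-yl)-2,3,5,6-tetramethoxyphenyl]ethenamine | COc1ccc2c(-c3c(OC)c(OC)c(/C=C/NCc4ccccc4)c(OC)c3OC)cn(S(=O)(=O)c3ccc(C)cc3)c2c1
F6 | step 9 | 1-benzyl-3-[4-(6-methoxy-1-tosylindol-3-yl)-2,3,5,6-tetramethoxyphenyl]indol-5-ol | COc1ccc2c(-c3c(OC)c(OC)c(-c4cn(Cc5ccccc5)c5ccc(O)cc45)c(OC)c3OC)cn(S(=O)(=O)c3ccc(C)cc3)c2c1
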